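In a one-step world substrate and coupling partner meet directly, and doubling the partner doubles the rate. But south holds twice the coupling partner of west, and its last reading is 13.2% against 12.9%, a gap of 0.3 percentage points where one reading scatters by 0.5 points. So two colleagues set the partner aside and reckon with the free catalyst.

all flasks: substrate 10 mM

| charge | coupling partner | free catalyst | remark | time |
|---|---|---|---|---|
| west | 49 mM | 100 µM | run made earlier |  |
| south | 99 mM | 100 µM | run made earlier |  |
| east | 40 mM | 140 µM | run made earlier |  |
| dawn | 40.0 mM | 100 µM |  | 5.0 h |
| winter | 80.0 mM | 400 µM |  | 5.0 h |

| run | time / h | target / % |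
|---|---|---|
| west | 0.333 | 0.3 |
| west | 0.833 | 3.6 |
| west | 1.50 | 5.6 |
| west | 2.50 | 8.9 |
| west | 4.00 | 12.9 |
| south | 0.333 | 1.2 |
| south | 0.833 | 3.4 |
| south | 1.50 | 6.1 |
| south | 2.50 | 8.7 |
| south | 4.00 | 13.2 |
| east | 0.667 | 4.1 |
| east | 1.33 | 6.1 |
| east | 2.00 | 10.3 |
| east | 3.00 | 13.7 |
| east | 4.00 | 17.6 |

(scatter of a reading: 0.5 percentage points)

* the flask that ends with the higher amount of target, in percent of the substrate charged, or "neither" when 2 percentage points or less lies between them (dawn / winter / neither)
* final target, as a percentage of the substrate charged, in dawn
* final target, as a percentage of the substrate charged, in winter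

- the numbers in the tables scatter with a standard deviation of 0.5 points

Both use the exposure, c(free catalyst) times time. East gives 2.89 mM·h from its last reading, and west, with a different catalyst charge, gives 2.90 mM·h. This is the exposure constant: the exposure over which the fraction of substrate not yet turned to target falls by a factor e.

Dawn has an exposure of 0.500 mM·h, winter 2.00 mM·h. The first colleague holds that the catalyst works at a fixed pace, so target rises in a straight line with exposure. East's slope then puts dawn at 15.7% and winter at 62.9%.

The second holds that the rate follows the remaining substrate, a pseudo-first-order view. It joins the start, where the line holds, to the far end, where the rate dies away: the unconverted fraction is exp(−exposure/E). That gives dawn 15.9% and winter 49.9%. I side with the second, and on these figures winter ends higher.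

The forecast takes the same side and names winter, with 16% for dawn and 46% for winter, below my winter figure, with the warning “saturation or inhibition could lower it”.

The flask gives winter: dawn 16.1%, winter 46.0%. The straight line fails in winter, but at dawn's small exposure its 15.7% stands beside the result.

    substrate + free catalyst → catalyst intermediate A (k = 0.606 M⁻¹ s⁻¹)
    coupling partner + catalyst intermediate A → catalyst intermediate B (k = 15.5 M⁻¹ s⁻¹)
    catalyst intermediate B → catalyst intermediate C (k = 0.00195 s⁻¹)
    catalyst intermediate C ⇌ free catalyst + target (K = 0.00210 M, k = 0.00742 s⁻¹)
    target ⇌ isomer of the product (K = 0.536, k = 2.95 × 10⁻⁵ s⁻¹)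

A neighbour of dawn with 0.17 mM of free catalyst has an exposure of 0.850 mM·h, so E gives 25.5%, and that flask ends at 25.2%. The difference in free catalyst is the main reason that winter ends higher than dawn: with that difference taken away, winter's target ends at 16.1% instead of 46.0%.

The data are calculated for substances that don't exist, noise included.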